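## Retrosynthetic overview
1. Target ⇒ last step: E-selective cross-metathesis at C10=C11 between a C1–C10 homoallylic acetate (west) and an α-methylene-β-hydroxy-γ-lactone (east). Chain numbering: C1 = OCH2, C8 = CHOAc, C12 = CHOH, C13 = ring CH–O, C19 = lactone C=O.
2. Lactone ⇐ trans-vinyl epoxide tert-butyl ester: the C19 carboxyl oxygen attacks allylic C13 with inversion, as in the presumed lactonisation of the C19 acid onto oxidised C13. This gives the trans C12-OH/C13 pattern in one step.
3. Vinyl epoxide ⇐ asymmetric sulfur-ylide epoxidation of 3-methylbut-2-enal with the isothiocineole sulfonium salt of tert-butyl 2-(bromomethyl)acrylate (sets C12 and C13).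
4. West fragment ⇐ nerol: esterification, SeO2 oxidation of the E-methyl group to the C8 enal, catalytic asymmetric allylboration (sets C8), acetylation.
5. Ring order: there is one ring, the γ-lactone; it is closed in the east fragment before the fragments are joined.

Assumption: (E)-3-methylpent-2-enoic acid and both antipodes of isothiocineole are bought, and the senses of induction of the chiral sulfide and of the chiral phosphoric acid are taken from their published models — if either proves opposite here, its antipode is used with no other change.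

## Route

Step 1
Reactants: 1 nerol; 2 (2E)-3-methylpent-2-enoic acid
Product: 3 (2Z)-3,7-dimethylocta-2,6-dien-1-yl (2E)-3-methylpent-2-enoate
Conditions: DCC (1.1 equiv), DMAP (0.1 equiv), CH2Cl2, 0 °C → rt
Reagents that add atoms: none
Why: Steglich esterification of an unhindered primary allylic alcohol under neutral carbodiimide activation, which leaves the 2Z alkene and the E enoate untouched because no acid chloride or amine base is present to deconjugate the enoate.

Step 2
Reactants: 3 (2Z)-3,7-dimethylocta-2,6-dien-1-yl (2E)-3-methylpent-2-enoate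
Product: 5 (2Z,6E)-3,7-dimethyl-8-oxoocta-2,6-dien-1-yl (2E)-3-methylpent-2-enoate, via allylic alcohol 4 (not isolated)
Conditions: SeO2 (0.3 equiv), t-BuOOH (2 equiv), CH2Cl2, 0 °C → rt; then crude, MnO2 (10 equiv), CH2Cl2, rt
Reagents that add atoms: tert-butyl hydroperoxide, CC(C)(C)OO (source of the new oxygen, relayed by catalytic SeO2, O=[Se]=O)
Why: Catalytic SeO2 allylic oxidation (ene reaction then [2,3]-sigmatropic shift) attacks only the electron-rich terminal trisubstituted alkene and specifically its E-methyl group, the ester-deactivated C2 alkene and the enoate being inert, and MnO2 then converges the alcohol/aldehyde mixture to the 6E enal by selective allylic alcohol oxidation.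

Step 3
Reactants: 5 (2Z,6E)-3,7-dimethyl-8-oxoocta-2,6-dien-1-yl (2E)-3-methylpent-2-enoate
Product: 7 (2Z,6E,8S)-8-hydroxy-3,7-dimethylundeca-2,6,10-trien-1-yl (2E)-3-methylpent-2-enoate, via pinacol borate ester 6 (not isolated)
Conditions: allylB(pin) (1.2 equiv), (S)-TRIP [(S)-3,3'-bis(2,4,6-triisopropylphenyl)-1,1'-binaphthyl-2,2'-diyl hydrogen phosphate] (5 mol %), toluene, −30 °C; aq. NaHCO3 work-up
Reagents that add atoms: allylboronic acid pinacol ester, C=CCB1OC(C)(C)C(C)(C)O1
Why: Chiral phosphoric acid-catalysed allylboration through a closed chair transition state in which the (S)-acid hydrogen-bonds to a boronate oxygen and exposes the Si face of the enal, which gives the 8S carbinol by 1,2-addition while the esters do not react.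

Step 4
Reactants: 7 (2Z,6E,8S)-8-hydroxy-3,7-dimethylundeca-2,6,10-trien-1-yl (2E)-3-methylpent-2-enoate
Product: 8 (2Z,6E,8S)-8-acetoxy-3,7-dimethylundeca-2,6,10-trien-1-yl (2E)-3-methylpent-2-enoate
Conditions: Ac2O (1.5 equiv), pyridine, DMAP (cat.), CH2Cl2, 0 °C → rt
Reagents that add atoms: acetic anhydride, CC(=O)OC(C)=O
Why: DMAP-catalysed O-acylation of the secondary alcohol, which proceeds with retention at C8 because the C–O bond is not broken.

Step 5
Reactants: 9 tert-butyl 2-(bromomethyl)prop-2-enoate; 10 (1S,4S,5S)-isothiocineole; 11 3-methylbut-2-enal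
Product: 14 tert-butyl 2-[(2S,3S)-3-(2-methylprop-1-en-1-yl)oxiran-2-yl]prop-2-enoate, via sulfonium bromide 12 (not isolated), via sulfur ylide 13 (not isolated)
Conditions: 9 + 10 (1.05 equiv), MeCN, rt, 3 h; then 11 (1.5 equiv), Cs2CO3 (1.2 equiv), −20 → 0 °C; chromatography on Et3N-washed silica
Reagents that add atoms: none
Why: Proposed new method: the 2-(alkoxycarbonyl)allyl bromide alkylates the sulfide (SN2 and SN2′ give the same salt), Cs2CO3 forms the ester-acidified allylic sulfonium ylide whose conformation and open face are fixed by the bicyclic sulfide (the aldehyde adds to the face remote from CMe2), 1,2-addition to the β,β-disubstituted enal gives the anti-betaine and ring closure expels the sulfide to give the trans-(2S,3S)-vinyl epoxide with both stereocentres set at once; the closest known reactions are the Corey–Chaykovsky-type asymmetric epoxidations of aldehydes, enals included, with benzyl and 2-substituted allyl sulfonium salts of isothiocineole.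

Step 6
Reactants: 14 tert-butyl 2-[(2S,3S)-3-(2-methylprop-1-en-1-yl)oxiran-2-yl]prop-2-enoate
Product: 15 (4S,5R)-4-hydroxy-3-methylidene-5-(2-methylprop-1-en-1-yl)oxolan-2-one
Conditions: (±)-camphor-10-sulfonic acid (10 mol %), 4 Å MS, CH2Cl2, −20 → 0 °C
Reagents that add atoms: none
Why: Acid-triggered epoxide-opening lactonisation in which protonation weakens the allylic C–O bond of the vinyl epoxide, the tert-butyl ester carbonyl oxygen attacks that carbon from the backside in a five-membered closure (neighbouring-group participation as in tert-butyl carbonate and ester epoxide cyclisations) and the tert-butoxy oxocarbenium ion loses isobutene, so the ring-oxygen carbon is inverted to R while the epoxide oxygen stays on the other carbon as the S carbinol, which gives the trans lactone.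

Step 7
Reactants: 8 (2Z,6E,8S)-8-acetoxy-3,7-dimethylundeca-2,6,10-trien-1-yl (2E)-3-methylpent-2-enoate; 15 (4S,5R)-4-hydroxy-3-methylidene-5-(2-methylprop-1-en-1-yl)oxolan-2-one
Product: 16 (2Z,6E,8S)-8-acetoxy-10-[(3E,4S,5R)-4-hydroxy-5-(2-methylprop-1-en-1-yl)-2-oxooxolan-3-ylidene]-3,7-dimethyldeca-2,6-dien-1-yl (2E)-3-methylpent-2-enoate (CNP0168501.1)
Conditions: 15 (2.5 equiv), second-generation Hoveyda–Grubbs catalyst RuCl2(H2IMes)(=CH-C6H4-2-OiPr) (10 mol %), 2,6-dichloro-1,4-benzoquinone (20 mol %), CH2Cl2, 40 °C, Ar sparge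
Reagents that add atoms: none
Why: Cross-metathesis between a type 1 terminal alkene and a non-homodimerising 1,1-disubstituted α-methylene lactone gives the thermodynamically favoured E-alkylidene lactone with the chain anti to the carbonyl, the benzoquinone suppresses ruthenium hydride isomerisation, the trisubstituted and conjugated alkenes react far more slowly, and no stereocentre is touched.

## Compound list
1 | nerol, (2Z)-3,7-dimethylocta-2,6-dien-1-ol | OC/C=C(/C)CCC=C(C)C | starting material
2 | (2E)-3-methylpent-2-enoic acid | CC/C(C)=C/C(=O)O | starting material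
3 | (2Z)-3,7-dimethylocta-2,6-dien-1-yl (2E)-3-methylpent-2-enoate | CC/C(C)=C/C(=O)OC/C=C(/C)CCC=C(C)C | intermediate
4 | (2Z,6E)-8-hydroxy-3,7-dimethylocta-2,6-dien-1-yl (2E)-3-methylpent-2-enoate (formed in the flask, not isolated) | CC/C(C)=C/C(=O)OC/C=C(/C)CC/C=C(\C)CO | intermediate
5 | (2Z,6E)-3,7-dimethyl-8-oxoocta-2,6-dien-1-yl (2E)-3-methylpent-2-enoate | CC/C(C)=C/C(=O)OC/C=C(/C)CC/C=C(\C)C=O | intermediate
6 | pinacol borate ester of 7, O–B(pin) on the 8S oxygen (formed in the flask, hydrolysed at work-up) | CC/C(C)=C/C(=O)OC/C=C(/C)CC/C=C(\C)[C@H](CC=C)OB1OC(C)(C)C(C)(C)O1 | intermediate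
7 | (2Z,6E,8S)-8-hydroxy-3,7-dimethylundeca-2,6,10-trien-1-yl (2E)-3-methylpent-2-enoate | CC/C(C)=C/C(=O)OC/C=C(/C)CC/C=C(\C)[C@H](CC=C)O | intermediate
8 | (2Z,6E,8S)-8-acetoxy-3,7-dimethylundeca-2,6,10-trien-1-yl (2E)-3-methylpent-2-enoate | CC/C(C)=C/C(=O)OC/C=C(/C)CC/C=C(\C)[C@H](CC=C)OC(C)=O | intermediate
9 | tert-butyl 2-(bromomethyl)prop-2-enoate | C=C(CBr)C(=O)OC(C)(C)C | starting material
10 | (1S,4S,5S)-isothiocineole, (1S,4S,5S)-4,7,7-trimethyl-6-thiabicyclo[3.2.1]octane | C[C@H]1CC[C@H]2C[C@@H]1SC2(C)C | starting material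
11 | 3-methylbut-2-enal | CC(C)=CC=O | starting material
12 | (1S,4S,5S)-6-[2-(tert-butoxycarbonyl)prop-2-en-1-yl]-4,7,7-trimethyl-6-thiabicyclo[3.2.1]octan-6-ium bromide, alkylated on the exo lone pair (formed in the flask, not isolated) | C[C@H]1CC[C@H]2C[C@@H]1[S@+](CC(=C)C(=O)OC(C)(C)C)C2(C)C.[Br-] | intermediate
13 | sulfur ylide of 12, carbanion on the S-CH carbon (formed in the flask, not isolated) | C[C@H]1CC[C@H]2C[C@@H]1[S@+]([CH-]C(=C)C(=O)OC(C)(C)C)C2(C)C | intermediate
14 | tert-butyl 2-[(2S,3S)-3-(2-methylprop-1-en-1-yl)oxiran-2-yl]prop-2-enoate (trans epoxide) | C=C(C(=O)OC(C)(C)C)[C@@H]1O[C@H]1C=C(C)C | intermediate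
15 | (4S,5R)-4-hydroxy-3-methylidene-5-(2-methylprop-1-en-1-yl)oxolan-2-one (trans lactone) | C=C1C(=O)O[C@H](C=C(C)C)[C@H]1O | intermediate
16 | (2Z,6E,8S)-8-acetoxy-10-[(3E,4S,5R)-4-hydroxy-5-(2-methylprop-1-en-1-yl)-2-oxooxolan-3-ylidene]-3,7-dimethyldeca-2,6-dien-1-yl (2E)-3-methylpent-2-enoate | CC/C(C)=C/C(=O)OC/C=C(/C)CC/C=C(\C)[C@H](C/C=C1/C(=O)O[C@H](C=C(C)C)[C@H]1O)OC(C)=O | target

## Step count and risk
Total steps: 7. Longest linear sequence: 5 (steps 1, 2, 3, 4, 7 from nerol); the east branch is 2 steps (5, 6) before the union.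

Steps most likely to fail:

Step 5 (ylide epoxidation). The ester-bearing allyl ylide may attack its own salt in an SN2′ sense, and its enantioselectivity and trans/cis ratio are untested. Fallback, resolution instead of reagent control, setting out from 9 and 11 and coming back at 15: 9 is quaternised with tetrahydrothiophene (acetone, rt) to 1-[2-(tert-butoxycarbonyl)prop-2-en-1-yl]thiolan-1-ium bromide F1. Cs2CO3 in MeCN turns this in the flask into the thiolanium ylide F2, which with 11 gives the racemic trans-epoxide F3. Camphorsulfonic acid as in step 6 then gives the racemic trans-lactone F4. Lipase from Burkholderia cepacia with vinyl acetate in MTBE at 30 °C, run to about 55% conversion, is expected by the empirical size rule for lipases (large group = ring carbon carrying the isobutenyl group) to acetylate the (4R,5S)-enantiomer to (2S,3R)-4-methylidene-2-(2-methylprop-1-en-1-yl)-5-oxooxolan-3-yl acetate F5. This leaves 15, which is separated on silica.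

Step 6 (epoxide-opening lactonisation). The dimethylvinyl epoxide may ionise fully, giving cis/trans scrambling, elimination to a dienol or hydride shift. Fallback, setting out from 14 and coming back at 15: the allylic carbon is first opened intermolecularly with water (THF/H2O 4:1, HClO4 1 mol %, 0 °C, SN2-type attack with inversion) to tert-butyl (3S,4R)-3,4-dihydroxy-6-methyl-2-methylidenehept-5-enoate F6. The ring is then closed by acyl transfer (PPTS, toluene, 50 °C, loss of tert-butanol). The ring-closing bond becomes the acyl C–O bond and no cationic carbon is involved in the closure.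

Step 7 (cross-metathesis). The free allylic hydroxyl next to the methylene group may divert the catalyst (isomerisation to a tetronic acid), and the isobutenyl group may take part. Fallback, a changed order of events, setting out from 8 and 14 and coming back at 16: 8 is cross-metathesised with the acyclic, hydroxyl-free acrylate 14 (same catalyst and additive, CH2Cl2, 40 °C) to tert-butyl (2E,5S,6E,10Z)-5-acetoxy-6,10-dimethyl-12-{[(2E)-3-methylpent-2-enoyl]oxy}-2-[(2S,3S)-3-(2-methylprop-1-en-1-yl)oxiran-2-yl]dodeca-2,6,10-trienoate F7. The lactone is then closed as the last step on the full chain (camphorsulfonic acid 10 mol %, CH2Cl2, −20 °C), which gives 16 directly. The allylic acetate and the neryl ester ionise far less readily than the dimethylvinyl epoxide.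

## Further compounds
F1 | step 5 | 1-[2-(tert-butoxycarbonyl)prop-2-en-1-yl]thiolan-1-ium bromide | C=C(C[S+]1CCCC1)C(=O)OC(C)(C)C.[Br-]
F2 | step 5 | thiolanium ylide of F1 (formed in the flask) | C=C([CH-][S+]1CCCC1)C(=O)OC(C)(C)C
F3 | step 5 | racemic trans-epoxide, tert-butyl 2-[(2S,3S)- and (2R,3R)-3-(2-methylprop-1-en-1-yl)oxiran-2-yl]prop-2-enoate, both enantiomers shown | C=C(C(=O)OC(C)(C)C)[C@@H]1O[C@H]1C=C(C)C.C=C(C(=O)OC(C)(C)C)[C@H]1O[C@@H]1C=C(C)C
F4 | step 5 | racemic trans-lactone, (4S,5R)- and (4R,5S)-4-hydroxy-3-methylidene-5-(2-methylprop-1-en-1-yl)oxolan-2-one, both enantiomers shown | C=C1C(=O)O[C@H](C=C(C)C)[C@H]1O.C=C1C(=O)O[C@@H](C=C(C)C)[C@@H]1O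
F5 | step 5 | (2S,3R)-4-methylidene-2-(2-methylprop-1-en-1-yl)-5-oxooxolan-3-yl acetate | C=C1C(=O)O[C@@H](C=C(C)C)[C@@H]1OC(C)=O
F6 | step 6 | tert-butyl (3S,4R)-3,4-dihydroxy-6-methyl-2-methylidenehept-5-enoate | C=C(C(=O)OC(C)(C)C)[C@H](O)[C@H](O)C=C(C)C
F7 | step 7 | tert-butyl (2E,5S,6E,10Z)-5-acetoxy-6,10-dimethyl-12-{[(2E)-3-methylpent-2-enoyl]oxy}-2-[(2S,3S)-3-(2-methylprop-1-en-1-yl)oxiran-2-yl]dodeca-2,6,10-trienoate | CC/C(C)=C/C(=O)OC/C=C(/C)CC/C=C(\C)[C@H](C/C=C(/C(=O)OC(C)(C)C)[C@@H]1O[C@H]1C=C(C)C)OC(C)=O
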